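**Plan**

Retrosynthesis: the C9–C10 and C17–C18 bonds of the saturated 25-membered lactone are first taken back to alkenes. Both C=C bonds are then cut, which frees C10–C17 as an eight-carbon cycloalkene and rejoins C9 to C18 as the ring alkene of a 17-membered lactone.
Forward: isoambrettolide 1 (17-membered ring, 16 carbons) takes up one molecule of cyclooctene 2 by ring-expansion metathesis, so the only ring of the route, the 25-membered diene lactone 3, arises in a single event. Hydrogenation then gives 24-tetracosanolide 4.
Enabling feature: the 24 ring carbons are the 16 of the 17-membered lactone plus the 8 of cyclooctene, and C2 to C24 are an unbroken run of CH2 groups, so alkenes left at C9=C10 and C17=C18 are erased by hydrogenation.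
Stereochemistry: the target has no stereocentre, and the alkene geometry of 1 and 3 is irrelevant because both alkenes end as CH2–CH2.

Key step: step 1

Assumption: commercial isoambrettolide is an E/Z mixture rich in the E isomer, and 3 should likewise form as a mixture of alkene isomers. Both are drawn as the E forms, and the geometry has no bearing on the route.

**Route**

Step 1
Reactants: 1 isoambrettolide, (E)-oxacycloheptadec-10-en-2-one; 2 (Z)-cyclooctene
Product: 3 (9E,17E)-tetracosa-9,17-dien-24-olide
Conditions: RuCl2(H2IMes)(PCy3)(=CHPh) (second-generation Grubbs catalyst, 1 mol % on 1), 1 (5 equiv, 0.02 M), CH2Cl2, 40 °C, argon; 2 (1 equiv) in CH2Cl2 by syringe pump over 8 h; then ethyl vinyl ether; silica plug, Kugelrohr recovery of 1 for recycling, AgNO3-impregnated silica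
Reagents that add atoms: none
Why: Proposed new method: the ruthenium benzylidene, and after the first turnover the alkylidene it hands on, opens strained cyclooctene 2 to a chain-end alkylidene, this undergoes cross metathesis with the C9=C10 alkene of 1 and thereby opens the 17-membered ring, and the open-chain alkylidene then back-bites on the alkene at the far end of its C8 segment, which forms C9=C10 and C17=C18 of 3 and passes the carbene on. The closest known reaction types are the ring-expansion metathesis of cycloalkenes with acyclic dienes (ring-opening, cross and ring-closing cascade) and the ring–chain equilibration of macrocyclic alkenes by ruthenium carbenes, whereas a single cyclooctene insertion into an unstrained macrolide has not been shown. The 25-membered ring closes by macrocyclic ring-closing metathesis, an intramolecular [2+2] cycloaddition and cycloreversion through a ruthenacyclobutane, which the dilution (0.02 M) favours over chain growth. No stereocentre arises, and the E/Z make-up of the two new alkenes is immaterial because step 2 saturates both. The step needs ring-size selectivity for exactly one C8 unit per lactone, and since full equilibration would favour the smaller rings (1 plus the cyclic cyclooctene dimer cyclohexadeca-1,9-diene), it is run under kinetic control: 1 is kept in fivefold excess so that each opened cyclooctene meets a lactone alkene, 2 is fed slowly so that it never accumulates, and the carbene is quenched at low conversion of 1. The substrate suits this because its ester sits seven and six CH2 groups away from the alkene and cannot chelate or deactivate ruthenium, and because 1, 3 and the over-inserted lactones differ by whole C8H14 units and by their number of alkenes, so that 1 can be distilled off for recycling and 3 purified on AgNO3-impregnated silica.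

Step 2
Reactants: 3 (9E,17E)-tetracosa-9,17-dien-24-olide
Product: 4 24-tetracosanolide (oxacyclopentacosan-2-one)
Conditions: H2 (1 atm), 10% Pd/C, EtOAc, rt
Reagents that add atoms: none
Why: Catalytic heterogeneous hydrogenation should saturate both unhindered 1,2-disubstituted ring alkenes while the lactone, whose C–O bond is neither allylic nor benzylic, stays intact, and any double-bond migration on the metal is harmless because every position from C2 to C24 ends as CH2.

**Compound list**

1 | isoambrettolide, (E)-oxacycloheptadec-10-en-2-one | O=C1CCCCCCC/C=C/CCCCCCO1 | starting material
2 | (Z)-cyclooctene | C1CC/C=C\CCC1 | starting material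
3 | (9E,17E)-tetracosa-9,17-dien-24-olide, (10E,18E)-oxacyclopentacosa-10,18-dien-2-one | O=C1CCCCCCC/C=C/CCCCCC/C=C/CCCCCCO1 | intermediate
4 | 24-tetracosanolide, oxacyclopentacosan-2-one | O=C1CCCCCCCCCCCCCCCCCCCCCCCO1 | target

Total step count: 2
Longest linear sequence: 2 steps (1 → 3 → 4)

**Steps most likely to fail**

The route has only two steps, so both are ranked and there is no third entry.

Step 1 (carries the label). What may go wrong: loss of ring-size control. The cyclooctene units may pair with each other to lactone-free cyclic oligomers, or enter one lactone twice. Secondary metathesis may also redistribute the inserted C8 unit before the quench, so that 3 would form only as a minor component that is hard to enrich.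

Fallback, by known chemistry, replaces metathesis by olefination and macrolactonisation. It sets out from 1. Partial reduction with iBu2AlH in CH2Cl2 at −78 °C should open the lactone to (E)-16-hydroxyhexadec-9-enal F1. The C8 unit is brought in as (7-carboxyheptyl)triphenylphosphonium bromide F2, made from 8-bromooctanoic acid and triphenylphosphine in refluxing acetonitrile. Its ylide (KN(SiMe3)2, THF) should undergo a Wittig reaction with F1, in the way carboxyalkyl ylides are routinely coupled with free hydroxy aldehydes, to give (8Z,17E)-24-hydroxytetracosa-8,17-dienoic acid F3. Yamaguchi macrolactonisation (2,4,6-trichlorobenzoyl chloride, Et3N, then DMAP in refluxing toluene at high dilution) should close the 25-membered ring as (8Z,17E)-tetracosa-8,17-dien-24-olide F4. Hydrogenation of F4 under the conditions of step 2 comes back to the route at 4.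

Step 2. What may go wrong: stalling of the heterogeneous hydrogenation through poisoning of the palladium surface by ruthenium, phosphine or silver residues carried over from step 1, which would leave partly saturated lactone that is hard to separate from 4.

Fallback: it sets out from 3 and uses a metal-free reduction with diimide, generated in the flask from p-toluenesulfonyl hydrazide and NaOAc in refluxing THF–water. This should saturate both disubstituted alkenes and arrive directly at 4 without any new compound on the way.

**Further compounds**

F1 | step 1 | (E)-16-hydroxyhexadec-9-enal | O=CCCCCCCC/C=C/CCCCCCO
F2 | step 1 | (7-carboxyheptyl)triphenylphosphonium bromide | OC(=O)CCCCCCC[P+](c1ccccc1)(c1ccccc1)c1ccccc1.[Br-]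
F3 | step 1 | (8Z,17E)-24-hydroxytetracosa-8,17-dienoic acid | OC(=O)CCCCCC/C=C\CCCCCCC/C=C/CCCCCCO
F4 | step 1 | (8Z,17E)-tetracosa-8,17-dien-24-olide | O=C1CCCCCC/C=C\CCCCCCC/C=C/CCCCCCO1
F0 | step 2 | none | none
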